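**Plan**

- Enabling feature: ring C holds an acyloin, C4(=O)–C3(OH). The carbinol carbon C3 carries ring B and is joined through C2–O1 to ring A, so a ring-A aldehyde (future C4) and a tethered B-ring aryl ketone (future C3) form a benzoin pair.
- Cuts, in order: the two MOM O–C bonds (5-O, 4'-O); C3–C4 (benzoin); O1–C2 (phenol alkylation); C1'–C(=O) (aryllithium plus Weinreb amide); the two aryl–prenyl bonds; the O-methyl bond on ring A.
- Forward: ring A is C-prenylated, methylated at O4 and MOM-protected at O6. Ring B (bought with its O-methyl in place) is MOM-protected, prenylated between its oxygens and turned into the α-chloroketone. An ether link joins the halves, ring C closes, and the MOM groups come off last.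
- Stereochemistry: the only stereocentre, C3 (S by CIP analysis of the target SMILES), is set by a chiral triazolium carbene in the ring closure. C3 bears no hydrogen, so it cannot epimerise afterwards.

Key step: step 8

Assumption: the (5aS,10bR) antipode of the aminoindanol triazolium salt is written for step 8; its sense of induction on this aryl ketone is not certain, and the mirror-image salt, equally available, is used if the first run delivers the 3R ketol.
Remark: the catalyst-bound species of step 8 (carbene–aldehyde adduct, Breslow intermediate) never build up in stoichiometric amount and are described in the Why line, not numbered.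

**Route**

Step 1
Reactants: 1 2,4,6-trihydroxybenzaldehyde; 2 prenyl bromide (1-bromo-3-methylbut-2-ene)
Product: 3 2,4,6-trihydroxy-3-(3-methylbut-2-en-1-yl)benzaldehyde
Conditions: DBU (1.0 equiv), THF, 0 °C → rt
Reagents that add atoms: none
Why: C-alkylation of a phloroglucinol phenoxide (a vinylogous enolate) by an allylic bromide; C3 and C5 are equivalent, so only one mono-C-prenyl isomer can form, and one equivalent of bromide limits double prenylation.

Step 2
Reactants: 3 2,4,6-trihydroxy-3-(3-methylbut-2-en-1-yl)benzaldehyde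
Product: 4 2,6-dihydroxy-4-methoxy-3-(3-methylbut-2-en-1-yl)benzaldehyde
Conditions: Me2SO4 (1.0 equiv), K2CO3 (1.0 equiv), acetone, 0 °C → rt
Reagents that add atoms: dimethyl sulfate, COS(=O)(=O)OC
Why: Williamson methylation with one equivalent of electrophile should go mainly to the 4-OH, which is para to the formyl group, the most acidic, and never held in the hydrogen bond to the carbonyl oxygen that the 2- and 6-hydroxyls share.

Step 3
Reactants: 4 2,6-dihydroxy-4-methoxy-3-(3-methylbut-2-en-1-yl)benzaldehyde
Product: 5 2-hydroxy-4-methoxy-6-(methoxymethoxy)-3-(3-methylbut-2-en-1-yl)benzaldehyde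
Conditions: MOMCl (1.05 equiv), i-Pr2NEt, CH2Cl2, 0 °C
Reagents that add atoms: chloromethyl methyl ether, COCCl
Why: Regioselective MOM protection of a phenol: the 6-OH has only H-5 as its second neighbour while the 2-OH is buttressed by the prenyl CH2, so O6 should react first, and the last hydroxyl, then locked in the formyl chelate, reacts slowly.

Step 4
Reactants: 6 4-bromo-3-methoxyphenol
Product: 7 1-bromo-2-methoxy-4-(methoxymethoxy)benzene
Conditions: MOMCl, i-Pr2NEt, CH2Cl2, 0 °C → rt
Reagents that add atoms: chloromethyl methyl ether, COCCl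
Why: Routine MOM protection of an unhindered phenol; the acetal also becomes the stronger of the two ortho-directing groups that flank C3 in the next step.

Step 5
Reactants: 7 1-bromo-2-methoxy-4-(methoxymethoxy)benzene; 2 prenyl bromide
Product: 9 1-bromo-2-methoxy-4-(methoxymethoxy)-3-(3-methylbut-2-en-1-yl)benzene, via aryllithium 8 (not isolated)
Conditions: LiTMP, THF, −78 °C; then CuBr·SMe2 (10 mol %), 2, −78 → 0 °C
Reagents that add atoms: none
Why: Directed ortho-metalation with a lithium amide, which deprotonates without exchanging bromine: C3–H between the OMe and OMOM donors is the most acidic ring proton, the 2,6-dioxygenated aryllithium is meta to bromine (no aryne, no driving force for halogen migration), and copper-catalysed allylation at the primary carbon of 2 gives the linear prenyl arene.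

Step 6
Reactants: 9 1-bromo-2-methoxy-4-(methoxymethoxy)-3-(3-methylbut-2-en-1-yl)benzene; 10 2-chloro-N-methoxy-N-methylacetamide
Product: 13 2-chloro-1-[2-methoxy-4-(methoxymethoxy)-3-(3-methylbut-2-en-1-yl)phenyl]ethan-1-one, via aryllithium 11 (not isolated), via lithium hemiaminal adduct 12 (not isolated)
Conditions: n-BuLi, THF, −78 °C; then 10, −78 → −40 °C; aq. NH4Cl
Reagents that add atoms: none
Why: Bromine–lithium exchange at −78 °C outruns any deprotonation, and the aryllithium adds only once to the Weinreb amide because the chelated tetrahedral adduct collapses only on work-up (Weinreb ketone synthesis), which gives the α-chloroketone without any halogenating reagent near the prenyl alkene.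

Step 7
Reactants: 5 2-hydroxy-4-methoxy-6-(methoxymethoxy)-3-(3-methylbut-2-en-1-yl)benzaldehyde; 13 2-chloro-1-[2-methoxy-4-(methoxymethoxy)-3-(3-methylbut-2-en-1-yl)phenyl]ethan-1-one
Product: 14 4-methoxy-2-{2-[2-methoxy-4-(methoxymethoxy)-3-(3-methylbut-2-en-1-yl)phenyl]-2-oxoethoxy}-6-(methoxymethoxy)-3-(3-methylbut-2-en-1-yl)benzaldehyde
Conditions: K2CO3, KI (10 mol %), DMF, rt
Reagents that add atoms: none
Why: Williamson etherification of the one free phenol with an activated α-haloketone (iodide-catalysed SN2); carbonate base at room temperature should keep the product from the intramolecular aldol condensation that leads to a 2-aroylbenzofuran.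

Step 8
Reactants: 14 the keto-aldehyde of step 7
Product: 15 (3S)-3-hydroxy-7-methoxy-3-[2-methoxy-4-(methoxymethoxy)-3-(3-methylbut-2-en-1-yl)phenyl]-5-(methoxymethoxy)-8-(3-methylbut-2-en-1-yl)-2,3-dihydro-4H-chromen-4-one
Conditions: (5aS,10bR)-2-(pentafluorophenyl)-5a,10b-dihydro-4H,6H-indeno[2,1-b][1,2,4]triazolo[4,3-d][1,4]oxazin-2-ium tetrafluoroborate (20 mol %), Et3N (20 mol %), toluene, Ar, rt → 40 °C
Reagents that add atoms: none
Why: The triazolylidene freed by Et3N adds to the formyl carbon, proton transfer gives the Breslow enaminol, this acyl-anion equivalent attacks the tethered aryl ketone, and collapse of the adduct releases the carbene and the tertiary ketol. The closest known reaction is the carbene-catalysed intramolecular crossed aldehyde–ketone benzoin of 2-(2-oxoalkoxy)benzaldehydes to 3-hydroxychroman-4-ones. Ring C (O1–C2–C3–C4–C4a–C8a) closes by 6-exo-trig attack of C4 on the ketone carbon C3. C3 is set by the catalyst: the fused aminoindanol backbone blocks one face of the Breslow intermediate, so the ketone is met on a single enantioface, taken here to give 3S. The step needs chemoselectivity for benzoin over base-mediated aldol of the O–CH2–C(=O) unit onto the aldehyde; only the aldehyde can become the nucleophile, and a weak amine base in a non-polar solvent keeps enolate chemistry slow.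

Step 9
Reactants: 15 the bis-MOM ketol of step 8
Product: 16 sophonorol F, (3S)-3,5-dihydroxy-3-[4-hydroxy-2-methoxy-3-(3-methylbut-2-en-1-yl)phenyl]-7-methoxy-8-(3-methylbut-2-en-1-yl)-2,3-dihydro-4H-chromen-4-one
Conditions: 1 M HCl in MeOH, 0 °C → rt
Reagents that add atoms: none
Why: Acid-catalysed acetal exchange of both aryl MOM ethers with the solvent; dilute acid at room temperature should spare the prenyl groups and the tertiary α-ketol, whose ionisation is disfavoured by the adjacent carbonyl.

**Compound list**

1 | 2,4,6-trihydroxybenzaldehyde | O=Cc1c(O)cc(O)cc1O | starting material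
2 | prenyl bromide (1-bromo-3-methylbut-2-ene) | CC(C)=CCBr | starting material
3 | 2,4,6-trihydroxy-3-(3-methylbut-2-en-1-yl)benzaldehyde | O=Cc1c(O)cc(O)c(CC=C(C)C)c1O | intermediate
4 | 2,6-dihydroxy-4-methoxy-3-(3-methylbut-2-en-1-yl)benzaldehyde | O=Cc1c(O)cc(OC)c(CC=C(C)C)c1O | intermediate
5 | 2-hydroxy-4-methoxy-6-(methoxymethoxy)-3-(3-methylbut-2-en-1-yl)benzaldehyde | O=Cc1c(OCOC)cc(OC)c(CC=C(C)C)c1O | intermediate
6 | 4-bromo-3-methoxyphenol | COc1cc(O)ccc1Br | starting material
7 | 1-bromo-2-methoxy-4-(methoxymethoxy)benzene | COCOc1ccc(Br)c(OC)c1 | intermediate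
8 | [3-bromo-2-methoxy-6-(methoxymethoxy)phenyl]lithium | [Li]c1c(OC)c(Br)ccc1OCOC | intermediate
9 | 1-bromo-2-methoxy-4-(methoxymethoxy)-3-(3-methylbut-2-en-1-yl)benzene | COCOc1ccc(Br)c(OC)c1CC=C(C)C | intermediate
10 | 2-chloro-N-methoxy-N-methylacetamide | CON(C)C(=O)CCl | starting material
11 | [2-methoxy-4-(methoxymethoxy)-3-(3-methylbut-2-en-1-yl)phenyl]lithium | [Li]c1ccc(OCOC)c(CC=C(C)C)c1OC | intermediate
12 | lithium 2-chloro-1-[methoxy(methyl)amino]-1-[2-methoxy-4-(methoxymethoxy)-3-(3-methylbut-2-en-1-yl)phenyl]ethan-1-olate | [Li]OC(CCl)(N(C)OC)c1ccc(OCOC)c(CC=C(C)C)c1OC | intermediate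
13 | 2-chloro-1-[2-methoxy-4-(methoxymethoxy)-3-(3-methylbut-2-en-1-yl)phenyl]ethan-1-one | O=C(CCl)c1ccc(OCOC)c(CC=C(C)C)c1OC | intermediate
14 | 4-methoxy-2-{2-[2-methoxy-4-(methoxymethoxy)-3-(3-methylbut-2-en-1-yl)phenyl]-2-oxoethoxy}-6-(methoxymethoxy)-3-(3-methylbut-2-en-1-yl)benzaldehyde | COc1cc(OCOC)c(C=O)c(OCC(=O)c2ccc(OCOC)c(CC=C(C)C)c2OC)c1CC=C(C)C | intermediate
15 | (3S)-3-hydroxy-7-methoxy-3-[2-methoxy-4-(methoxymethoxy)-3-(3-methylbut-2-en-1-yl)phenyl]-5-(methoxymethoxy)-8-(3-methylbut-2-en-1-yl)-2,3-dihydro-4H-chromen-4-one | COc1cc(OCOC)c2c(c1CC=C(C)C)OC[C@@](O)(c1ccc(OCOC)c(CC=C(C)C)c1OC)C2=O | intermediate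
16 | sophonorol F, (3S)-3,5-dihydroxy-3-[4-hydroxy-2-methoxy-3-(3-methylbut-2-en-1-yl)phenyl]-7-methoxy-8-(3-methylbut-2-en-1-yl)-2,3-dihydro-4H-chromen-4-one | COc1cc(O)c2c(c1CC=C(C)C)OC[C@@](O)(c1ccc(O)c(CC=C(C)C)c1OC)C2=O | target

**Count**

Total steps: 9. Longest linear sequence: 6 steps (1, 2, 3, 7, 8, 9; the B-ring branch 4, 5, 6, 7, 8, 9 is equally long).

**Steps most likely to fail**

Step 8. The carbene may add slowly to a formyl group flanked by two ortho oxygens on an electron-rich ring, base-induced aldol cyclisation to a benzofuran may overtake the benzoin, or the enantioface discrimination at the ketone may be insufficient. Fallback: stereocontrol by the catalyst is given up for resolution. From 14, closure with a small achiral azolium salt (3-benzyl-5-(2-hydroxyethyl)-4-methylthiazolium chloride, Et3N, t-BuOH, 40 °C), which reaches a hindered aldehyde more easily, should give the racemic ketol F1. Its enantiomers are separated by preparative chromatography on a chiral stationary phase, and the 3S enantiomer is 15, where the route resumes.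

Step 2. Methylation may spread to the 6-OH or go twice, because the 4-OH is now flanked by the prenyl group. Fallback: methylate before the prenyl group is present and bring the prenyl in by sigmatropic transfer. From 1, Me2SO4/K2CO3 in acetone on the unhindered 4-OH should give 2,6-dihydroxy-4-methoxybenzaldehyde F2. Mono-O-alkylation with 2 (K2CO3, acetone; the second hydroxyl stays chelated) gives 2-hydroxy-4-methoxy-6-[(3-methylbut-2-en-1-yl)oxy]benzaldehyde F3. A Eu(fod)3-catalysed (or thermal, N,N-diethylaniline) tandem Claisen–Cope shift then moves the prenyl group from O6 via C5 to C3, para to the oxygen it leaves, and the route is rejoined at 4.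

Step 7. Alkylation of the hindered, chelated phenoxide may be sluggish, and the carbonate base may drive the product into intramolecular aldol condensation (Rap–Stoermer pathway). Fallback: form the ether without base by a Mitsunobu reaction. From 13, sodium formate in DMF gives 2-[2-methoxy-4-(methoxymethoxy)-3-(3-methylbut-2-en-1-yl)phenyl]-2-oxoethyl formate F4. Brief methanolysis (cat. K2CO3, MeOH, 0 °C) gives 2-hydroxy-1-[2-methoxy-4-(methoxymethoxy)-3-(3-methylbut-2-en-1-yl)phenyl]ethan-1-one F5. Coupling of F5 with phenol 5 (PPh3, DIAD, toluene, 0 °C → rt) returns to the route at 14.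

**Further compounds**

F1 | step 8 | racemic 3-hydroxy-7-methoxy-3-[2-methoxy-4-(methoxymethoxy)-3-(3-methylbut-2-en-1-yl)phenyl]-5-(methoxymethoxy)-8-(3-methylbut-2-en-1-yl)-2,3-dihydro-4H-chromen-4-one | COc1cc(OCOC)c2c(c1CC=C(C)C)OCC(O)(c1ccc(OCOC)c(CC=C(C)C)c1OC)C2=O
F2 | step 2 | 2,6-dihydroxy-4-methoxybenzaldehyde | O=Cc1c(O)cc(OC)cc1O
F3 | step 2 | 2-hydroxy-4-methoxy-6-[(3-methylbut-2-en-1-yl)oxy]benzaldehyde | O=Cc1c(O)cc(OC)cc1OCC=C(C)C
F4 | step 7 | 2-[2-methoxy-4-(methoxymethoxy)-3-(3-methylbut-2-en-1-yl)phenyl]-2-oxoethyl formate | O=COCC(=O)c1ccc(OCOC)c(CC=C(C)C)c1OC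
F5 | step 7 | 2-hydroxy-1-[2-methoxy-4-(methoxymethoxy)-3-(3-methylbut-2-en-1-yl)phenyl]ethan-1-one | O=C(CO)c1ccc(OCOC)c(CC=C(C)C)c1OC
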